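## The problem

The target 21 is a linear hexamer of oxygenated benzene rings, lettered A to F from the 2,4,6-trihydroxyphenoxy end, held together only by five diaryl ether oxygens, so the whole chain has to be assembled by C–O bond formation between electron-rich arenes. It has no stereocentre and no other stereogenic element, so no centre can or need control another and the difficulty is purely regiochemical. In every ether one carbon is flanked by two oxygen-bearing carbons (C2 of ring A, C4 of rings B, C and E, C6 of ring D) while the other has at least one ortho hydrogen (C1 of rings B to F); such couplings go best with the oxygen nucleophile on the flanked carbon and the leaving group on the open one. Ring D breaks the repeat: five contiguous oxygens (aryl ethers at C1 and C6, hydroxyls at C3, C4 and C5) surround a single CH at C2, and two of them must be joined to different trimeric fragments. The fifteen free phenols make 21 prone to air oxidation, above all in base, and its phloroglucinol- and pyrogallol-type rings are readily attacked by electrophiles. Every hydroxyl must therefore travel protected and be released in the last step under non-oxidising, non-basic conditions. The feature that opens the key step is ring D itself: C6(O)–C5(O)–C4(O)–C3(O) is the four-carbon, four-oxygen skeleton of a squaric ester, and C1(O)–C2(H) is a 1-alkoxyvinyl unit.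

## Retrosynthesis

**Unmasking (21 from 20).** The last operation cuts fifteen O–alkyl bonds: twelve methyl ethers on rings A, B, C, E and F and three isopropyl ethers on ring D. Methyl is chosen because the protected monomers 9, 10, 14 and 18 can then be bought, so five of the six rings need no protecting-group steps. The isopropyl groups come from squarate 2 and from the one selective alkylation on ring D. A benzyl ether and hydrogenolysis endgame would be gentler, but each monomer would then cost several steps and the squarate-derived ethers would remain. The forward reaction must be an exhaustive Lewis-acid dealkylation that leaves diaryl ethers alone and keeps the polyphenol in acid.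

**Central ether (20 from 13 and 19).** The bond cut is O(ring D C1)–C4(ring C). This halves the hexamer into two trimers, whereas any other final cut gives a pentamer and a monomer. It is also the cut the key step dictates, because ring D is delivered with oxygen at C1. The price is that the oxygen lies on the less hindered side, so the carbon partner is the doubly flanked bromide of 19. The forward reaction must be a palladium-catalysed C–O coupling with a bulky phosphine that can form a diaryl ether with three ortho substituents. This is the weakest point of the plan.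

**Ring D to ring E ether (13 from 12, 12 from 8 and 11).** Phenol 13 comes from tert-butyl ether 12 by acidolysis. The tert-butyl group is the only ether in the molecule that acid removes without touching methyl, isopropyl or diaryl ethers. Cutting 12 at O(ring D C6)–C1(ring E) gives phenol 8 and bromide 11. Here the polarity is the favourable one: oxygen on the flanked carbon, halide on the open carbon. This ether is made before the central one so that the more hindered phenol meets the less hindered halide while C1 is still masked.

**Telling the hydroxyls apart (8 from 7).** Cutting the O–isopropyl bond at the C3 oxygen leads to hydroquinone 7. Its two hydroxyls differ sharply in environment: one has an ortho hydrogen, the other lies between tert-butoxy and isopropoxy groups. A secondary alkyl halide should take the open one.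

**Ring D (7 from 4, 4 from 2 and 3).** The C2–C3 bond of ring D is cut, which unravels the benzene ring to cyclobutenone 4. No arene substitution chemistry could place five differentiated oxygens around one ring as directly. The tert-butoxy carbon becomes C1, the carbinol carbon C6, the squarate carbons C5 and C4, the ketene carbon C3 and the vinyl CH2 carbon C2. Cutting the carbinol–vinyl bond of 4 gives squarate 2 and vinyllithium 3, made from vinyl ether 1. The precursors are two small purchasable liquids.

**Ring E–F fragment (11 from 9 and 10).** The bond cut is O(ring E C4)–C1(ring F). A copper-mediated oxidative coupling of phenol 9 with boronic acid 10 is preferred over a halide-based coupling because it leaves the bromide of 9 untouched, and that bromide is needed next.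

**Ring A–B–C fragment (19 from 18 and 17, 17 from 9 and 16, 16 from 14).** Both cuts place the oxygen on the flanked carbon (phenols 18 and 9) and the halide on the open carbon. Dihalide 16 carries an open iodide for the first coupling and a flanked bromide that survives to become the electrophile of the central union. Phenol 9 serves a second time, as ring B. Compound 16 should arise from 14 by sterically directed C–H borylation to boronate 15 and iododeboronation.

## Roads not taken

Alternative 1: double nucleophilic substitution on a metal-activated ring E.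
- Cut: both ether bonds of ring E are broken. The electrophile is the sandwich salt cyclopentadienyl(2,5-dichloro-1,3-dimethoxybenzene)ruthenium hexafluorophosphate A1, a cationic arene complex of divalent ruthenium.
- Forward key step: on complex A1 the phenoxide of the ring A–B–C–D tetramer phenol A2 displaces the open chloride, the phenoxide of 3,4,5-trimethoxyphenol A3 then displaces the flanked chloride, and irradiation in acetonitrile releases the permethylated hexamer A4.
- Merits: coordination to the metal turns the electron-rich chloroarene of A1 into a strong electrophile, so even the ether at a doubly flanked carbon forms under mild conditions. For the two ethers of ring E this is probably more dependable than steps 4 and 5 of the chosen plan, and the same activation would be the better answer to step 10.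
- Weak points: the tetramer A2 already contains ring D with its five contiguous oxygens and the awkward ring C–D ether, so the hardest part of the molecule is moved into a starting material. Ruthenium is stoichiometric in A1. The second substitution takes place on a ring already deactivated by the first aryloxy group. Release of the arene must compete with binding of the other electron-rich rings of A4.
- Comparison: A4 needs the same exhaustive demethylation as 20, so the endgame is no gentler. The chosen plan sets against it catalytic metals, purchasable monomers and an actual construction of ring D.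

Alternative 2: ring A built on the oxygen of ring B by polyketide-type folding.
- Cut: carbon–carbon bonds of ring A are broken, leading back to the open-chain dimethyl 4-aryloxy-3,5-dioxoheptanedioate A5.
- Forward key step: a methoxide base folds A5 by Claisen condensation (6-exo-trig) and enolisation to the methyl trihydroxybenzoate A6.
- Merits: the ether at the flanked carbon of ring A is made at the sp3 stage by simple alkylation, no transition metal is needed, and the phloroglucinol pattern appears automatically. For ring A alone this is the more elegant construction.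
- Weak points: the ring A–B ether is the easiest one to make conventionally (step 9 does it in one operation). A5 can form pyrones or expel the aryloxy group. The ester of A6 must later be removed by decarboxylation, and three new phenols must be protected.
- Comparison: it spends about five steps on one ether and leaves rings C to F, including all of ring D, unsolved. De novo ring synthesis pays where the substitution pattern is unique, which is ring D.

Alternative 3: ten hydroxyls traced back to formyl groups.
- Cut: ten aryl C–O bonds are broken at once, leading back to the hexamer deca-aldehyde A7.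
- Forward key step: a peracid converts all ten formyl groups of A7 to formates by aryl migration, and methanolysis gives the decaphenol pentabenzyl ether A8.
- Merits: the formyl groups activate exactly the flanked carbons for nucleophilic aromatic substitution, which is a better solution to ether formation than the copper and palladium couplings of steps 5 and 10. The remaining benzyl ethers of A8 fall by hydrogenolysis, which is gentler than step 11.
- Weak points: ten oxidations on one molecule must all proceed by aryl rather than hydride migration, starting from rings made electron-poor by two formyl groups each. As the reaction advances, A7 turns into an electron-rich polyphenol exposed to excess peracid. The ring D portion of A7, with two formyl groups and three oxygens, is itself a multistep problem.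
- Comparison: partial failure in a tenfold step cannot be repaired. The chosen plan's decisive step is a single unimolecular reaction on a sixteen-carbon compound at the start of the route, where failure is cheap.

Key step: step 2

Remark on the chemistry: the target has no stereogenic element; the only stereocentre met on the way, the carbinol carbon of 4, forms as a racemate and is destroyed in step 2. Compounds 1, 2, 9, 10, 14 and 18 are taken as purchasable.

## Route

Step 1
Reactants: 1 tert-butyl vinyl ether; 2 diisopropyl squarate (3,4-diisopropoxycyclobut-3-ene-1,2-dione)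
Product: 4 4-(1-tert-butoxyvinyl)-4-hydroxy-2,3-diisopropoxycyclobut-2-en-1-one (racemic), via (1-tert-butoxyvinyl)lithium 3 (not isolated)
Conditions: 1 (1.5 equiv), t-BuLi (1.1 equiv), THF, −78 to 0 °C; then 2 (1.0 equiv), THF, −78 °C; H2O quench
Reagents that add atoms: none
Why: Alpha-lithiation of an alkyl vinyl ether followed by 1,2-addition of the vinyllithium to one of the two equivalent ketone carbonyls of the squarate, which are more electrophilic than the vinylogous ester carbons at low temperature. The carbinol centre forms as a racemate and is erased in step 2; a neutral water quench and base-washed glassware should protect the acid-labile tert-butyl enol ether.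

Step 2
Reactants: 4 4-(1-tert-butoxyvinyl)-4-hydroxy-2,3-diisopropoxycyclobut-2-en-1-one
Product: 7 5-tert-butoxy-2,3-diisopropoxybenzene-1,4-diol, via dienylketene 5 (not isolated), via cyclohexadienone 6 (not isolated)
Conditions: toluene (degassed), 110 °C, Ar
Reagents that add atoms: none
Why: Heating 4 should cause conrotatory 4π electrocyclic opening of the C1–C4 bond of the cyclobutenone; the C4 hydroxyl, a donor, rotates outward, so the 1-tert-butoxyvinyl group turns inward and lies cis to the ketene in dienylketene 5. Thermal disrotatory 6π electrocyclisation of 5 then joins the ketene carbon to the vinyl CH2 carbon, which is the C2–C3 bond of ring D, and closes the six-membered ring as cyclohexadienone 6. Enolisation of 6 aromatises it to hydroquinone 7 and supplies the driving force. This is the known thermal ring expansion of 4-alkenyl-4-hydroxycyclobutenones to hydroquinones (Moore rearrangement). No stereocentre is formed and the racemic carbinol centre of 4 disappears. The step needs torquoselectivity (hydroxyl outward) and periselectivity (6π closure rather than lactonisation of the ketene by the hydroxyl); both follow from the outward hydroxyl, which cannot reach the ketene while the inward vinyl group lies beside it. Only one 6π closure is possible, so the lone CH must end between the tert-butoxy carbon and the ketene-derived hydroxyl carbon. Oxygen-free solvent and base-washed glassware should protect the enol ether of 4 and the air-sensitive product.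

Step 3
Reactants: 7 5-tert-butoxy-2,3-diisopropoxybenzene-1,4-diol
Product: 8 6-tert-butoxy-2,3,4-triisopropoxyphenol
Conditions: 2-iodopropane (1.2 equiv), K2CO3, DMF (degassed), rt, Ar
Reagents that add atoms: 2-iodopropane, CC(C)I
Why: Williamson ether synthesis with a secondary halide, which is sensitive to crowding at the nucleophile. The hydroxyl next to the ring CH should react, while the one between tert-butoxy and isopropoxy groups should not; this keeps the C6 oxygen of ring D free for arylation.

Step 4
Reactants: 9 4-bromo-2,6-dimethoxyphenol; 10 (3,4,5-trimethoxyphenyl)boronic acid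
Product: 11 5-(4-bromo-2,6-dimethoxyphenoxy)-1,2,3-trimethoxybenzene
Conditions: Cu(OAc)2 (1 equiv), pyridine, 4 Å MS, CH2Cl2, air, rt
Reagents that add atoms: none
Why: Chan–Lam coupling: the aryl group passes from boron to divalent copper, the phenoxide binds, oxidation gives trivalent copper and C–O reductive elimination follows at room temperature, where 2,6-disubstituted phenols are tolerated. The aryl bromide of 9 is inert under these conditions, so no halide selectivity is needed and the bromide is kept for step 5; air returns the copper to the divalent state.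

Step 5
Reactants: 8 6-tert-butoxy-2,3,4-triisopropoxyphenol; 11 5-(4-bromo-2,6-dimethoxyphenoxy)-1,2,3-trimethoxybenzene
Product: 12 1-tert-butoxy-2-[3,5-dimethoxy-4-(3,4,5-trimethoxyphenoxy)phenoxy]-3,4,5-triisopropoxybenzene
Conditions: CuI (20 mol %), picolinic acid (40 mol %), K3PO4, DMSO, 100 °C, Ar
Reagents that add atoms: none
Why: Ligand-accelerated Ullmann ether synthesis in its favourable polarity: a phenoxide flanked by two oxygens attacks an aryl bromide with two ortho hydrogens, and the picolinate ligand on monovalent copper is the system known to couple 2,6-disubstituted phenols. The tert-butyl ether is stable to base.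

Step 6
Reactants: 12 1-tert-butoxy-2-[3,5-dimethoxy-4-(3,4,5-trimethoxyphenoxy)phenoxy]-3,4,5-triisopropoxybenzene
Product: 13 2-[3,5-dimethoxy-4-(3,4,5-trimethoxyphenoxy)phenoxy]-3,4,5-triisopropoxyphenol
Conditions: CF3CO2H, CH2Cl2, 0 °C to rt
Reagents that add atoms: none
Why: Acidolysis of an aryl tert-butyl ether by ionisation at the tertiary carbon; methyl, isopropyl and diaryl ethers are inert to this acid. Every ring CH of 12 lies between two oxygen substituents, so the tert-butyl cation meets only crowded ring positions and should leave as 2-methylpropene.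

Step 7
Reactants: 14 2-bromo-1,3-dimethoxybenzene
Product: 16 2-bromo-5-iodo-1,3-dimethoxybenzene, via arylboronate 15 (not isolated)
Conditions: [Ir(OMe)(cod)]2 (1.5 mol %), 4,4′-di-tert-butyl-2,2′-bipyridine (3 mol %), B2pin2, THF, 80 °C; then CuI (10 mol %), 1,10-phenanthroline (20 mol %), KI, MeOH/H2O, air, 80 °C
Reagents that add atoms: potassium iodide, [K+].[I-]
Why: Sterically controlled iridium-catalysed C–H borylation takes place at C5, the only CH without an ortho substituent, and tolerates the aryl bromide. Copper-catalysed iododeboronation in the same flask then replaces boron by iodine at that carbon.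

Step 8
Reactants: 9 4-bromo-2,6-dimethoxyphenol; 16 2-bromo-5-iodo-1,3-dimethoxybenzene
Product: 17 2-bromo-5-(4-bromo-2,6-dimethoxyphenoxy)-1,3-dimethoxybenzene
Conditions: CuI (10 mol %), picolinic acid (20 mol %), K3PO4, DMSO, 80 °C, Ar
Reagents that add atoms: none
Why: Ullmann ether synthesis with halide discrimination: monovalent copper activates the C–I bond far faster than a C–Br bond. The bromide of 16 is also shielded by two methoxy groups, and the bromide of 9 lies para to a phenoxide, so only the iodide should be replaced.

Step 9
Reactants: 17 2-bromo-5-(4-bromo-2,6-dimethoxyphenoxy)-1,3-dimethoxybenzene; 18 2,4,6-trimethoxyphenol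
Product: 19 2-[4-(4-bromo-3,5-dimethoxyphenoxy)-3,5-dimethoxyphenoxy]-1,3,5-trimethoxybenzene
Conditions: CuI (20 mol %), picolinic acid (40 mol %), K3PO4, DMSO, 100 °C, Ar
Reagents that add atoms: none
Why: Ullmann ether synthesis with site selection by crowding: the ring B bromide has two ortho hydrogens and the ring C bromide two ortho methoxy groups. The bulky 2,6-dimethoxyphenoxide of 18 should magnify this difference; argon prevents copper-mediated oxidation of the electron-rich phenol.

Step 10
Reactants: 13 2-[3,5-dimethoxy-4-(3,4,5-trimethoxyphenoxy)phenoxy]-3,4,5-triisopropoxyphenol; 19 2-[4-(4-bromo-3,5-dimethoxyphenoxy)-3,5-dimethoxyphenoxy]-1,3,5-trimethoxybenzene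
Product: 20 1-{4-[2,6-dimethoxy-4-(2,4,6-trimethoxyphenoxy)phenoxy]-2,6-dimethoxyphenoxy}-2-[3,5-dimethoxy-4-(3,4,5-trimethoxyphenoxy)phenoxy]-3,4,5-triisopropoxybenzene (the target with twelve methyl ethers on rings A, B, C, E, F and three isopropyl ethers on ring D)
Conditions: Pd(OAc)2 (5 mol %), 2-di-tert-butylphosphino-2′,4′,6′-triisopropylbiphenyl (t-BuXPhos, 10 mol %), K3PO4, toluene, 110 °C, Ar
Reagents that add atoms: none
Why: Palladium-catalysed diaryl ether synthesis: zerovalent palladium bearing the bulky dialkylbiarylphosphine inserts into the hindered C–Br bond, the phenoxide of 13 replaces bromide, and C–O reductive elimination is driven by the crowding that the two ortho methoxy groups and the ligand create. This ligand class is the one known to couple ortho-substituted, electron-rich aryl halides with ortho-substituted phenols.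

Step 11
Reactants: 20 the fully alkylated hexamer
Product: 21 2-{4-[4-(2-{3,5-dihydroxy-4-(3,4,5-trihydroxyphenoxy)phenoxy}-3,4,5-trihydroxyphenoxy)-3,5-dihydroxyphenoxy]-3,5-dihydroxyphenoxy}benzene-1,3,5-triol (CNP0175585.0)
Conditions: BBr3 (excess), CH2Cl2, −78 °C to rt, Ar; then H2O, 0 °C
Reagents that add atoms: none
Why: Lewis-acid ether cleavage: BBr3 binds each alkyl aryl ether oxygen and bromide removes the methyl or isopropyl group at its sp3 carbon, whereas diaryl ethers offer no such carbon and stay intact. The aryl borates hydrolyse on work-up, and the acidic, non-oxidising medium suits the air-sensitive polyphenol.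

## Compound list

1 | tert-butyl vinyl ether | C=COC(C)(C)C | starting material
2 | diisopropyl squarate (3,4-diisopropoxycyclobut-3-ene-1,2-dione) | CC(C)OC1=C(OC(C)C)C(=O)C1=O | starting material
3 | (1-tert-butoxyvinyl)lithium | [Li]C(=C)OC(C)(C)C | intermediate
4 | 4-(1-tert-butoxyvinyl)-4-hydroxy-2,3-diisopropoxycyclobut-2-en-1-one (racemic) | O=C1C(OC(C)C)=C(OC(C)C)C1(O)C(=C)OC(C)(C)C | intermediate
5 | (3Z)-5-tert-butoxy-4-hydroxy-2,3-diisopropoxyhexa-1,3,5-trien-1-one (dienylketene) | O=C=C(OC(C)C)/C(OC(C)C)=C(O)\C(=C)OC(C)(C)C | intermediate
6 | 5-tert-butoxy-4-hydroxy-2,3-diisopropoxycyclohexa-2,4-dien-1-one | O=C1CC(OC(C)(C)C)=C(O)C(OC(C)C)=C1OC(C)C | intermediate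
7 | 5-tert-butoxy-2,3-diisopropoxybenzene-1,4-diol | Oc1cc(OC(C)(C)C)c(O)c(OC(C)C)c1OC(C)C | intermediate
8 | 6-tert-butoxy-2,3,4-triisopropoxyphenol | CC(C)Oc1cc(OC(C)(C)C)c(O)c(OC(C)C)c1OC(C)C | intermediate
9 | 4-bromo-2,6-dimethoxyphenol | COc1cc(Br)cc(OC)c1O | starting material
10 | (3,4,5-trimethoxyphenyl)boronic acid | COc1cc(B(O)O)cc(OC)c1OC | starting material
11 | 5-(4-bromo-2,6-dimethoxyphenoxy)-1,2,3-trimethoxybenzene | COc1cc(Br)cc(OC)c1Oc1cc(OC)c(OC)c(OC)c1 | intermediate
12 | 1-tert-butoxy-2-[3,5-dimethoxy-4-(3,4,5-trimethoxyphenoxy)phenoxy]-3,4,5-triisopropoxybenzene | CC(C)(C)Oc1cc(OC(C)C)c(OC(C)C)c(OC(C)C)c1Oc1cc(OC)c(Oc2cc(OC)c(OC)c(OC)c2)c(OC)c1 | intermediate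
13 | 2-[3,5-dimethoxy-4-(3,4,5-trimethoxyphenoxy)phenoxy]-3,4,5-triisopropoxyphenol | Oc1cc(OC(C)C)c(OC(C)C)c(OC(C)C)c1Oc1cc(OC)c(Oc2cc(OC)c(OC)c(OC)c2)c(OC)c1 | intermediate
14 | 2-bromo-1,3-dimethoxybenzene | COc1cccc(OC)c1Br | starting material
15 | 2-(4-bromo-3,5-dimethoxyphenyl)-4,4,5,5-tetramethyl-1,3,2-dioxaborolane | COc1cc(B2OC(C)(C)C(C)(C)O2)cc(OC)c1Br | intermediate
16 | 2-bromo-5-iodo-1,3-dimethoxybenzene | COc1cc(I)cc(OC)c1Br | intermediate
17 | 2-bromo-5-(4-bromo-2,6-dimethoxyphenoxy)-1,3-dimethoxybenzene | COc1cc(Oc2c(OC)cc(Br)cc2OC)cc(OC)c1Br | intermediate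
18 | 2,4,6-trimethoxyphenol | COc1cc(OC)c(O)c(OC)c1 | starting material
19 | 2-[4-(4-bromo-3,5-dimethoxyphenoxy)-3,5-dimethoxyphenoxy]-1,3,5-trimethoxybenzene | COc1cc(OC)c(Oc2cc(OC)c(Oc3cc(OC)c(Br)c(OC)c3)c(OC)c2)c(OC)c1 | intermediate
20 | 1-{4-[2,6-dimethoxy-4-(2,4,6-trimethoxyphenoxy)phenoxy]-2,6-dimethoxyphenoxy}-2-[3,5-dimethoxy-4-(3,4,5-trimethoxyphenoxy)phenoxy]-3,4,5-triisopropoxybenzene | COc1cc(OC)c(Oc2cc(OC)c(Oc3cc(OC)c(Oc4cc(OC(C)C)c(OC(C)C)c(OC(C)C)c4Oc4cc(OC)c(Oc5cc(OC)c(OC)c(OC)c5)c(OC)c4)c(OC)c3)c(OC)c2)c(OC)c1 | intermediate
21 | 2-{4-[4-(2-{3,5-dihydroxy-4-(3,4,5-trihydroxyphenoxy)phenoxy}-3,4,5-trihydroxyphenoxy)-3,5-dihydroxyphenoxy]-3,5-dihydroxyphenoxy}benzene-1,3,5-triol (CNP0175585.0) | Oc1cc(O)c(Oc2cc(O)c(Oc3cc(O)c(Oc4cc(O)c(O)c(O)c4Oc4cc(O)c(Oc5cc(O)c(O)c(O)c5)c(O)c4)c(O)c3)c(O)c2)c(O)c1 | target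

## Step count and risks

Total step count: 11. Longest linear sequence: 7 steps (1, 2, 3, 5, 6, 10, 11).

**Step 2 (key step).** The most likely failures are hydrolytic loss of the tert-butyl enol ether of 4 on trace acid before ring opening and air oxidation of the electron-rich hydroquinone during isolation. Erosion of torquoselectivity, leading to lactonisation of the ketene, is less likely. The fallback sets out from 4 and changes what is isolated: the thermolysis is followed in the same flask by deliberate oxidation with air to the quinone 2-tert-butoxy-5,6-diisopropoxycyclohexa-2,5-diene-1,4-dione F1, which should survive chromatography and storage. Reduction of F1 with aqueous Na2S2O4 immediately before step 3 brings the route back at 7.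

**Step 3.** Steric discrimination between the two hydroxyls may be incomplete, giving alkylation at the flanked oxygen or double alkylation, and the hydroquinonate may oxidise in base. The fallback fixes the differentiation before the ring is made and sets out from 2. The addition mixture of 3 and 2 is quenched with chlorotrimethylsilane instead of water to give racemic 4-(1-tert-butoxyvinyl)-2,3-diisopropoxy-4-(trimethylsilyloxy)cyclobut-2-en-1-one F2. Thermolysis of F2 in toluene (same cascade, siloxy group outward) should give 5-tert-butoxy-2,3-diisopropoxy-4-(trimethylsilyloxy)phenol F3, in which only the ketene-derived hydroxyl is free. Mitsunobu etherification of F3 with propan-2-ol (PPh3, diisopropyl azodicarboxylate), neutral so that the silyl group stays in place, gives (6-tert-butoxy-2,3,4-triisopropoxyphenoxy)trimethylsilane F4. K2CO3 in methanol removes the silyl group of F4 and the route is rejoined at 8.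

**Step 5.** The phenoxide of 8 lies between tert-butoxy and isopropoxy groups and bromide 11 is electron-rich, so coupling may be slow enough for reduction of the bromide or oxidation of the phenol to take over. The fallback sets out from 11 and changes the carbon partner from a halide to an arylboron. Bromine–lithium exchange (n-BuLi, THF, −78 °C), B(OiPr)3 and aqueous acid give [3,5-dimethoxy-4-(3,4,5-trimethoxyphenoxy)phenyl]boronic acid F5. Chan–Lam coupling of F5 with 8 (Cu(OAc)2, pyridine, air, rt) rejoins the route at 12.

**Step 9.** Site selection between the two bromides of 17 may be imperfect, and in step 8 the open bromide of the product may react further. The fallback sets out from 9 and removes both halide selections. Benzylation (benzyl bromide, K2CO3) gives 2-(benzyloxy)-5-bromo-1,3-dimethoxybenzene F6. Ullmann coupling of F6 with 18 gives 2-[4-(benzyloxy)-3,5-dimethoxyphenoxy]-1,3,5-trimethoxybenzene F7. Hydrogenolysis of F7 (H2, Pd/C) frees 2,6-dimethoxy-4-(2,4,6-trimethoxyphenoxy)phenol F8. Ullmann coupling of F8 with 16, where only an iodide competes with a flanked bromide, rejoins the route at 19.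

**Step 10.** Oxidative addition or C–O reductive elimination at the doubly flanked, electron-rich bromide may fail, with reductive loss of bromine from 19 as the competing process. The fallback sets out from 13 and grows rings C, B and A one at a time with an activated electrophile, 4-bromo-3,5-dimethoxybenzaldehyde, whose para formyl group makes the flanked bromide reactive. Each cycle is a copper-catalysed coupling (CuI, picolinic acid, K3PO4, DMSO) followed by Baeyer–Villiger oxidation with a peracid and methanolysis of the formate (Dakin-type), which turns the formyl group into the next open phenol. The first cycle gives 4-{2-[3,5-dimethoxy-4-(3,4,5-trimethoxyphenoxy)phenoxy]-3,4,5-triisopropoxyphenoxy}-3,5-dimethoxybenzaldehyde F9 and from it 4-{2-[3,5-dimethoxy-4-(3,4,5-trimethoxyphenoxy)phenoxy]-3,4,5-triisopropoxyphenoxy}-3,5-dimethoxyphenol F10. The second cycle gives the ring B aldehyde 4-(4-{2-[3,5-dimethoxy-4-(3,4,5-trimethoxyphenoxy)phenoxy]-3,4,5-triisopropoxyphenoxy}-3,5-dimethoxyphenoxy)-3,5-dimethoxybenzaldehyde F11 and then the phenol 4-(4-{2-[3,5-dimethoxy-4-(3,4,5-trimethoxyphenoxy)phenoxy]-3,4,5-triisopropoxyphenoxy}-3,5-dimethoxyphenoxy)-3,5-dimethoxyphenol F12. The third cycle gives the ring A aldehyde 4-[4-(4-{2-[3,5-dimethoxy-4-(3,4,5-trimethoxyphenoxy)phenoxy]-3,4,5-triisopropoxyphenoxy}-3,5-dimethoxyphenoxy)-3,5-dimethoxyphenoxy]-3,5-dimethoxybenzaldehyde F13 and then the phenol 4-[4-(4-{2-[3,5-dimethoxy-4-(3,4,5-trimethoxyphenoxy)phenoxy]-3,4,5-triisopropoxyphenoxy}-3,5-dimethoxyphenoxy)-3,5-dimethoxyphenoxy]-3,5-dimethoxyphenol F14. F14 differs from 20 only in a free hydroxyl in place of one methoxy group on ring A, so the conditions of step 11 applied to F14 bring the route back at 21. This detour is longer but never asks an unactivated flanked halide to couple.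

**Step 11.** Dealkylation may stop short at some of the fifteen ethers, and the free polyphenol may oxidise during purification. The fallback sets out from 20 and changes the isolation. The crude product of the BBr3 treatment is acetylated (acetic anhydride, pyridine) to the peracetylated hexamer F15 (all fifteen hydroxyls of 21 as acetates), which can be chromatographed on silica and separated from under-dealkylated material. Acid-catalysed methanolysis of F15 (HCl in methanol, Ar) then releases the phenols and returns the route at 21.

## Further compounds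

F1 | step 2 | 2-tert-butoxy-5,6-diisopropoxycyclohexa-2,5-diene-1,4-dione | O=C1C=C(OC(C)(C)C)C(=O)C(OC(C)C)=C1OC(C)C
F2 | step 3 | 4-(1-tert-butoxyvinyl)-2,3-diisopropoxy-4-(trimethylsilyloxy)cyclobut-2-en-1-one (racemic) | O=C1C(OC(C)C)=C(OC(C)C)C1(O[Si](C)(C)C)C(=C)OC(C)(C)C
F3 | step 3 | 5-tert-butoxy-2,3-diisopropoxy-4-(trimethylsilyloxy)phenol | Oc1cc(OC(C)(C)C)c(O[Si](C)(C)C)c(OC(C)C)c1OC(C)C
F4 | step 3 | (6-tert-butoxy-2,3,4-triisopropoxyphenoxy)trimethylsilane | CC(C)Oc1cc(OC(C)(C)C)c(O[Si](C)(C)C)c(OC(C)C)c1OC(C)C
F5 | step 5 | [3,5-dimethoxy-4-(3,4,5-trimethoxyphenoxy)phenyl]boronic acid | COc1cc(B(O)O)cc(OC)c1Oc1cc(OC)c(OC)c(OC)c1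
F6 | step 9 | 2-(benzyloxy)-5-bromo-1,3-dimethoxybenzene | COc1cc(Br)cc(OC)c1OCc1ccccc1
F7 | step 9 | 2-[4-(benzyloxy)-3,5-dimethoxyphenoxy]-1,3,5-trimethoxybenzene | COc1cc(OC)c(Oc2cc(OC)c(OCc3ccccc3)c(OC)c2)c(OC)c1
F8 | step 9 | 2,6-dimethoxy-4-(2,4,6-trimethoxyphenoxy)phenol | COc1cc(OC)c(Oc2cc(OC)c(O)c(OC)c2)c(OC)c1
F9 | step 10 | 4-{2-[3,5-dimethoxy-4-(3,4,5-trimethoxyphenoxy)phenoxy]-3,4,5-triisopropoxyphenoxy}-3,5-dimethoxybenzaldehyde | O=Cc1cc(OC)c(Oc2cc(OC(C)C)c(OC(C)C)c(OC(C)C)c2Oc2cc(OC)c(Oc3cc(OC)c(OC)c(OC)c3)c(OC)c2)c(OC)c1
F10 | step 10 | 4-{2-[3,5-dimethoxy-4-(3,4,5-trimethoxyphenoxy)phenoxy]-3,4,5-triisopropoxyphenoxy}-3,5-dimethoxyphenol | Oc1cc(OC)c(Oc2cc(OC(C)C)c(OC(C)C)c(OC(C)C)c2Oc2cc(OC)c(Oc3cc(OC)c(OC)c(OC)c3)c(OC)c2)c(OC)c1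
F11 | step 10 | 4-(4-{2-[3,5-dimethoxy-4-(3,4,5-trimethoxyphenoxy)phenoxy]-3,4,5-triisopropoxyphenoxy}-3,5-dimethoxyphenoxy)-3,5-dimethoxybenzaldehyde | O=Cc1cc(OC)c(Oc2cc(OC)c(Oc3cc(OC(C)C)c(OC(C)C)c(OC(C)C)c3Oc3cc(OC)c(Oc4cc(OC)c(OC)c(OC)c4)c(OC)c3)c(OC)c2)c(OC)c1
F12 | step 10 | 4-(4-{2-[3,5-dimethoxy-4-(3,4,5-trimethoxyphenoxy)phenoxy]-3,4,5-triisopropoxyphenoxy}-3,5-dimethoxyphenoxy)-3,5-dimethoxyphenol | Oc1cc(OC)c(Oc2cc(OC)c(Oc3cc(OC(C)C)c(OC(C)C)c(OC(C)C)c3Oc3cc(OC)c(Oc4cc(OC)c(OC)c(OC)c4)c(OC)c3)c(OC)c2)c(OC)c1
F13 | step 10 | 4-[4-(4-{2-[3,5-dimethoxy-4-(3,4,5-trimethoxyphenoxy)phenoxy]-3,4,5-triisopropoxyphenoxy}-3,5-dimethoxyphenoxy)-3,5-dimethoxyphenoxy]-3,5-dimethoxybenzaldehyde | O=Cc1cc(OC)c(Oc2cc(OC)c(Oc3cc(OC)c(Oc4cc(OC(C)C)c(OC(C)C)c(OC(C)C)c4Oc4cc(OC)c(Oc5cc(OC)c(OC)c(OC)c5)c(OC)c4)c(OC)c3)c(OC)c2)c(OC)c1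
F14 | step 10 | 4-[4-(4-{2-[3,5-dimethoxy-4-(3,4,5-trimethoxyphenoxy)phenoxy]-3,4,5-triisopropoxyphenoxy}-3,5-dimethoxyphenoxy)-3,5-dimethoxyphenoxy]-3,5-dimethoxyphenol | Oc1cc(OC)c(Oc2cc(OC)c(Oc3cc(OC)c(Oc4cc(OC(C)C)c(OC(C)C)c(OC(C)C)c4Oc4cc(OC)c(Oc5cc(OC)c(OC)c(OC)c5)c(OC)c4)c(OC)c3)c(OC)c2)c(OC)c1
F15 | step 11 | peracetylated hexamer (pentadecaacetate of 21, all fifteen hydroxyls as acetate esters) | CC(=O)Oc1cc(OC(C)=O)c(Oc2cc(OC(C)=O)c(Oc3cc(OC(C)=O)c(Oc4cc(OC(C)=O)c(OC(C)=O)c(OC(C)=O)c4Oc4cc(OC(C)=O)c(Oc5cc(OC(C)=O)c(OC(C)=O)c(OC(C)=O)c5)c(OC(C)=O)c4)c(OC(C)=O)c3)c(OC(C)=O)c2)c(OC(C)=O)c1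
A1 | alternative 1 | cyclopentadienyl(2,5-dichloro-1,3-dimethoxybenzene)ruthenium hexafluorophosphate (divalent ruthenium, arene bound through all six ring carbons; written as separate components) | COc1cc(Cl)cc(OC)c1Cl.c1cc[cH-]c1.[Ru+2].F[P-](F)(F)(F)(F)F
A2 | alternative 1 | 6-{4-[2,6-dimethoxy-4-(2,4,6-trimethoxyphenoxy)phenoxy]-2,6-dimethoxyphenoxy}-2,3,4-trimethoxyphenol (ring A–B–C–D phenol) | COc1cc(OC)c(Oc2cc(OC)c(Oc3cc(OC)c(Oc4cc(OC)c(OC)c(OC)c4O)c(OC)c3)c(OC)c2)c(OC)c1
A3 | alternative 1 | 3,4,5-trimethoxyphenol | COc1cc(O)cc(OC)c1OC
A4 | alternative 1 | permethylated target hexamer (pentadecamethyl ether of 21) | COc1cc(OC)c(Oc2cc(OC)c(Oc3cc(OC)c(Oc4cc(OC)c(OC)c(OC)c4Oc4cc(OC)c(Oc5cc(OC)c(OC)c(OC)c5)c(OC)c4)c(OC)c3)c(OC)c2)c(OC)c1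
A5 | alternative 2 | dimethyl 4-[4-(benzyloxy)-3,5-dimethoxyphenoxy]-3,5-dioxoheptanedioate | COC(=O)CC(=O)C(Oc1cc(OC)c(OCc2ccccc2)c(OC)c1)C(=O)CC(=O)OC
A6 | alternative 2 | methyl 3-[4-(benzyloxy)-3,5-dimethoxyphenoxy]-2,4,6-trihydroxybenzoate | COC(=O)c1c(O)cc(O)c(Oc2cc(OC)c(OCc3ccccc3)c(OC)c2)c1O
A7 | alternative 3 | hexamer deca-aldehyde pentabenzyl ether (formyl groups in place of the ten hydroxyls of A8) | O=Cc1cc(OCc9ccccc9)cc(C=O)c1Oc1cc(C=O)c(Oc2cc(C=O)c(Oc3cc(C=O)c(OCc9ccccc9)c(C=O)c3Oc3cc(C=O)c(Oc4cc(OCc9ccccc9)c(OCc9ccccc9)c(OCc9ccccc9)c4)c(C=O)c3)c(C=O)c2)c(C=O)c1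
A8 | alternative 3 | hexamer decaphenol pentabenzyl ether | Oc1cc(OCc9ccccc9)cc(O)c1Oc1cc(O)c(Oc2cc(O)c(Oc3cc(O)c(OCc9ccccc9)c(O)c3Oc3cc(O)c(Oc4cc(OCc9ccccc9)c(OCc9ccccc9)c(OCc9ccccc9)c4)c(O)c3)c(O)c2)c(O)c1
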